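**Retrosynthetic overview**
- Last bond made: ring B aryl–CH2. An aryl bromide (acceptor carbon) is coupled with palmitoyloxymethylzinc iodide. This is a formaldehyde carbon turned into a donor (d1 hydroxymethyl-anion synthon) that already carries the palmitate, and it is used on the unprotected bisphenol.
- The ring B phenol comes from an aldehyde by Baeyer–Villiger oxidation. Before that, the same aldehyde serves as the activating group for ether formation.
- The diaryl ether comes from a depside by Smiles rearrangement. The departing carboxylate is trapped as the methyl ester of ring A.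
- The depside comes from 2,6-dihydroxy-4-methylbenzoic acid and 3-bromo-2-hydroxy-5-methoxybenzaldehyde. The zinc reagent comes from palmitoyl chloride, paraformaldehyde, NaI and Zn.
- Rings: both benzene rings are bought intact and no ring is built. Only a transient six-membered spiro adduct appears, in the Smiles step.

Assumption: the SMILES has no stereocentre and the diaryl ether axis rotates freely, so the target is achiral and needs no stereocontrol; paraformaldehyde is drawn as its monomer.

**Step 1**
Reactants: 1 2,6-dihydroxy-4-methylbenzoic acid; 2 3-bromo-2-hydroxy-5-methoxybenzaldehyde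
Product: 4 2-bromo-6-formyl-4-methoxyphenyl 2,6-dihydroxy-4-methylbenzoate (depside), via mixed trifluoroacetic anhydride 3 (not isolated)
Conditions: (CF3CO)2O (2.5 equiv), toluene, 0 °C → rt, 16 h
Reagents that add atoms: none
Why: Mixed-anhydride esterification, in which the 2,6-dioxygenated aroyl trifluoroacetate acts as a stabilised acylium-type donor that acylates even the hindered, hydrogen-bonded phenol of 2, while the acidic medium leaves the chelated ortho-OH groups of 1 free and keeps the base-triggered rearrangement of step 2 from starting early; no stereocentre is formed.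

**Step 2**
Reactants: 4 depside
Product: 6 methyl 2-(2-bromo-6-formyl-4-methoxyphenoxy)-6-hydroxy-4-methylbenzoate, via potassium carboxylate 5 (not isolated)
Conditions: K2CO3 (1.5 equiv), 4 Å MS, dry DMSO, rt → 50 °C; then MeI (1.1 equiv), rt
Reagents that add atoms: methyl iodide, CI
Why: Smiles rearrangement (intramolecular SNAr through a six-membered spiro Meisenheimer adduct), in which a ring A phenoxide attacks the ester-bearing carbon of ring B (activated by the ortho formyl and ortho bromo groups) and the carboxylate leaves irreversibly, after which SN2 methylation takes the carboxylate and not the chelated salicylate OH; ring A is symmetric, so there is no regiochemical issue, and no stereocentre is formed.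

**Step 3**
Reactants: 6 methyl 2-(2-bromo-6-formyl-4-methoxyphenoxy)-6-hydroxy-4-methylbenzoate
Product: 8 methyl 2-(2-bromo-6-hydroxy-4-methoxyphenoxy)-6-hydroxy-4-methylbenzoate, via aryl formate 7 (not isolated)
Conditions: mCPBA (1.6 equiv), CH2Cl2, 0 °C → rt; aq Na2S2O3/NaHCO3 wash; then K2CO3 (0.1 equiv), MeOH, 0 °C, 15 min
Reagents that add atoms: mCPBA (3-chloroperoxybenzoic acid), O=C(OO)c1cccc(Cl)c1
Why: Baeyer–Villiger (Dakin-type) oxidation, in which the Criegee adduct of the aldehyde collapses with migration of the ortho-aryloxy aryl group to give the aryl formate, and catalytic carbonate in methanol transesterifies this formate within minutes while exchange at the hindered methyl benzoate would be degenerate; no stereocentre is formed.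

**Step 4**
Reactants: 9 palmitoyl chloride; 10 paraformaldehyde
Product: 12 iodomethyl palmitate, via chloromethyl palmitate 11 (not isolated)
Conditions: ZnCl2 (2 mol %), neat, 90 °C, 4 h; then NaI (1.5 equiv), acetone, rt, dark; short silica plug
Reagents that add atoms: sodium iodide, [Na+].[I-]
Why: ZnCl2-catalysed addition of the acyl chloride across formaldehyde (chloromethyl ester synthesis) followed by Finkelstein exchange, driven by precipitation of NaCl, gives the iodide needed for mild zinc insertion; no stereocentre is formed.

**Step 5 (key step)**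
Reactants: 8 methyl 2-(2-bromo-6-hydroxy-4-methoxyphenoxy)-6-hydroxy-4-methylbenzoate; 12 iodomethyl palmitate
Product: 14 Betaethrin E, via palmitoyloxymethylzinc iodide 13 (not isolated)
Conditions: 12 (3.5 equiv), Zn dust, THF, 10–15 °C, 2 h; solution added over 2 h to 8, Pd(OAc)2 (4 mol %), SPhos (8 mol %), THF, 25 → 45 °C; aq NH4Cl
Reagents that add atoms: none
Why: Proposed new method: zinc inserts into the carbon–iodine bond of 12 to give a carbonyl-chelated α-acyloxy organozinc, so the formaldehyde carbon changes from acceptor to donor, and this reagent transmetalates to the arylpalladium bromide formed from 8 by zerovalent palladium and reductively eliminates without any β-hydride pathway, the weakly basic zinc reagent coupling under SPhos faster than the phenols protonate it (the excess covers that loss); the closest known reaction types are Negishi couplings of pivaloyloxymethylzinc iodide-type hydroxymethyl-anion reagents and Negishi couplings of unprotected halophenols, and no stereocentre is formed.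

**Compound list**
1 | 2,6-dihydroxy-4-methylbenzoic acid | Cc1cc(O)c(C(=O)O)c(O)c1 | starting material
2 | 3-bromo-2-hydroxy-5-methoxybenzaldehyde | COc1cc(Br)c(O)c(C=O)c1 | starting material
3 | 2,6-dihydroxy-4-methylbenzoic trifluoroacetic anhydride | Cc1cc(O)c(C(=O)OC(=O)C(F)(F)F)c(O)c1 | intermediate
4 | 2-bromo-6-formyl-4-methoxyphenyl 2,6-dihydroxy-4-methylbenzoate | COc1cc(Br)c(OC(=O)c2c(O)cc(C)cc2O)c(C=O)c1 | intermediate
5 | potassium 2-(2-bromo-6-formyl-4-methoxyphenoxy)-6-hydroxy-4-methylbenzoate | COc1cc(Br)c(Oc2cc(C)cc(O)c2C(=O)[O-])c(C=O)c1.[K+] | intermediate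
6 | methyl 2-(2-bromo-6-formyl-4-methoxyphenoxy)-6-hydroxy-4-methylbenzoate | COc1cc(Br)c(Oc2cc(C)cc(O)c2C(=O)OC)c(C=O)c1 | intermediate
7 | methyl 2-[2-bromo-6-(formyloxy)-4-methoxyphenoxy]-6-hydroxy-4-methylbenzoate | COc1cc(Br)c(Oc2cc(C)cc(O)c2C(=O)OC)c(OC=O)c1 | intermediate
8 | methyl 2-(2-bromo-6-hydroxy-4-methoxyphenoxy)-6-hydroxy-4-methylbenzoate | COc1cc(O)c(Oc2cc(C)cc(O)c2C(=O)OC)c(Br)c1 | intermediate
9 | palmitoyl chloride | CCCCCCCCCCCCCCCC(=O)Cl | starting material
10 | paraformaldehyde (formaldehyde source) | C=O | starting material
11 | chloromethyl palmitate | CCCCCCCCCCCCCCCC(=O)OCCl | intermediate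
12 | iodomethyl palmitate | CCCCCCCCCCCCCCCC(=O)OCI | intermediate
13 | (palmitoyloxymethyl)zinc iodide | CCCCCCCCCCCCCCCC(=O)OC[Zn]I | intermediate
14 | Betaethrin E (achiral) | CCCCCCCCCCCCCCCC(=O)OCc1cc(OC)cc(O)c1Oc1cc(C)cc(O)c1C(=O)OC | target

**Total steps:** 5. **Longest linear sequence:** 4 (steps 1, 2, 3, 5).

**Steps most likely to fail**

Step 5.
- Risks: the two phenols may protonate 13. Oxidative addition into the hindered, electron-rich bromide may be slow. The chelated acyloxymethyl–palladium species may be slow to reductively eliminate.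
- Fallback: setting out from 8, a Stille coupling with (tributylstannyl)methanol (Pd(PPh3)4, dioxane, 100 °C) is used. This is a proton-tolerant hydroxymethyl-anion donor. It gives methyl 2-hydroxy-6-[2-hydroxy-6-(hydroxymethyl)-4-methoxyphenoxy]-4-methylbenzoate F1. A Mitsunobu esterification with palmitic acid (PPh3, DIAD, THF, 0 °C) activates only the aliphatic hydroxyl and leaves both phenols alone. It comes back to the route at 14.

Step 3.
- Risks: ring B is twisted out of conjugation with the ether oxygen and carries meta Br and meta OMe. Hydride migration to the carboxylic acid may therefore beat aryl migration.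
- Fallback: setting out from 6, MeMgBr (2.2 equiv, THF, −78 °C) gives racemic methyl 2-[2-bromo-6-(1-hydroxyethyl)-4-methoxyphenoxy]-6-hydroxy-4-methylbenzoate F2. Dess–Martin periodinane then gives methyl 2-(2-acetyl-6-bromo-4-methoxyphenoxy)-6-hydroxy-4-methylbenzoate F3. Baeyer–Villiger oxidation of this ketone (mCPBA, CF3CO2H, CH2Cl2) has only aryl and methyl competing, so it gives methyl 2-(2-acetoxy-6-bromo-4-methoxyphenoxy)-6-hydroxy-4-methylbenzoate F4. Catalytic K2CO3 in MeOH comes back to the route at 8. The ketone is introduced only after the ether is in place, so no enolate can attack a depside ester.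

Step 2 (and the hindered coupling of step 1 that feeds it).
- Risks: the para methoxy group deactivates ring B. The activated aryl ester may fragment or hydrolyse before it rearranges.
- Fallback: setting out from 2, deoxyfluorination (SO2F2, NMe4F, DMF, rt → 80 °C) passes through 2-bromo-6-formyl-4-methoxyphenyl fluorosulfate F5 and gives 3-bromo-2-fluoro-5-methoxybenzaldehyde F6. An intermolecular SNAr with purchased methyl 2,6-dihydroxy-4-methylbenzoate (2 equiv, Cs2CO3, DMF, 90 °C) comes back to the route at 6. This bypasses 3, 4 and 5.

**Further compounds**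
F1 | step 5 | methyl 2-hydroxy-6-[2-hydroxy-6-(hydroxymethyl)-4-methoxyphenoxy]-4-methylbenzoate | COc1cc(O)c(Oc2cc(C)cc(O)c2C(=O)OC)c(CO)c1
F2 | step 3 | methyl 2-[2-bromo-6-(1-hydroxyethyl)-4-methoxyphenoxy]-6-hydroxy-4-methylbenzoate (racemic) | COc1cc(Br)c(Oc2cc(C)cc(O)c2C(=O)OC)c(C(C)O)c1
F3 | step 3 | methyl 2-(2-acetyl-6-bromo-4-methoxyphenoxy)-6-hydroxy-4-methylbenzoate | COc1cc(Br)c(Oc2cc(C)cc(O)c2C(=O)OC)c(C(C)=O)c1
F4 | step 3 | methyl 2-(2-acetoxy-6-bromo-4-methoxyphenoxy)-6-hydroxy-4-methylbenzoate | COc1cc(Br)c(Oc2cc(C)cc(O)c2C(=O)OC)c(OC(C)=O)c1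
F5 | step 2 | 2-bromo-6-formyl-4-methoxyphenyl fluorosulfate | COc1cc(Br)c(OS(=O)(=O)F)c(C=O)c1
F6 | step 2 | 3-bromo-2-fluoro-5-methoxybenzaldehyde | COc1cc(Br)c(F)c(C=O)c1
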